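**Assumption:** the target has no stereocentres, only two E trisubstituted alkenes, so "single enantiomer" needs no enantioselective step.

## Retrosynthetic overview
1. Jaspaquinol ⇒ its bis-MOM ether (21) ⇒ reductive desulfonylation of allylic sulfone 20. Sulfone 20 comes from the late C8–C9 coupling: the anion of β-cyclogeranyl phenyl sulfone (8, C10 unit) alkylated with aryl-geranyl bromide (19, C10 unit plus aryl).
2. 19 ⇐ C4–C5 sulfone alkylation of TBS-protected sulfone 15 with aryl-prenyl bromide 13, followed by desulfonylation and OH→Br. Both C5 units come from isoprene monoepoxide (11): Cu-catalysed SN2′ arylation gives 12 and Pd/sulfinate opening gives 14.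
3. 8 ⇐ β-cyclogeraniol ⇐ enol triflate ⇐ 2,2,6-trimethylcyclohexanone ⇐ two α-methylations of 2-methylcyclohexanone.
4. No ring is formed in the route: the cyclohexene ring comes from 2-methylcyclohexanone and the arene from hydroquinone.

## Route

**Step 1**
Reactants: 1 (2-methylcyclohexanone)
Product: 2 (2,6-dimethylcyclohexanone, cis/trans mixture)
Conditions: LDA, THF, −78 °C; then MeI, −78 → 0 °C
Reagents that add atoms: MeI (CI)
Why: LDA gives the kinetic enolate at the less substituted C6, which SN2 methylation traps. The cis/trans mixture converges in step 2.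

**Step 2**
Reactants: 2
Product: 3 (2,2,6-trimethylcyclohexanone)
Conditions: LDA (0.95 equiv), THF, −78 °C; then MeI, DMPU, −78 → 0 °C
Reagents that add atoms: MeI (CI)
Why: 2 is symmetric, so either α-carbon gives the same product. This step builds the gem-dimethyl quaternary carbon.

**Step 3**
Reactants: 3
Product: 4 (2,6,6-trimethylcyclohex-1-en-1-yl triflate)
Conditions: LDA, THF, −78 °C; then PhNTf2, −78 °C → rt
Reagents that add atoms: PhNTf2 (FC(F)(F)S(=O)(=O)N(c1ccccc1)S(=O)(=O)C(F)(F)F)
Why: only C6–H is enolisable (C2 is quaternary), so the enol triflate forms with the tetrasubstituted alkene in the required position.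

**Step 4**
Reactants: 4
Product: 5 (methyl 2,6,6-trimethylcyclohex-1-ene-1-carboxylate)
Conditions: Pd(OAc)2 (5 mol%), PPh3, CO (1 atm), MeOH, Et3N, DMF, 60 °C
Reagents that add atoms: CO ([C-]#[O+]); MeOH (CO)
Why: Pd-catalysed alkoxycarbonylation of an enol triflate (Cacchi type) converts the C–OTf bond into C–CO2Me with the alkene retained.

**Step 5**
Reactants: 5
Product: 6 ((2,6,6-trimethylcyclohex-1-en-1-yl)methanol, β-cyclogeraniol)
Conditions: DIBAL-H (2.5 equiv), CH2Cl2, −78 → 0 °C
Reagents that add atoms: none
Why: hydride reduction of the ester to the primary allylic alcohol.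

**Step 6**
Reactants: 6
Product: 7 (β-cyclogeranyl bromide, crude)
Conditions: PBr3, Et2O, cat. pyridine, −20 → 0 °C
Reagents that add atoms: PBr3 (BrP(Br)Br)
Why: SN2 bromination of a primary allylic alcohol, used crude because the bromide is labile.

**Step 7**
Reactants: 7
Product: 8 (β-cyclogeranyl phenyl sulfone)
Conditions: PhSO2Na, DMF, rt
Reagents that add atoms: sodium benzenesulfinate ([Na+].[O-]S(=O)c1ccccc1)
Why: SN2 S-alkylation of the sulfinate gives the stable allylic sulfone that serves as the ring-side nucleophile.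

**Step 8**
Reactants: 9 (hydroquinone)
Product: 10 (1,4-bis(methoxymethoxy)benzene)
Conditions: MOMCl, i-Pr2NEt, CH2Cl2, 0 °C → rt
Reagents that add atoms: MOMCl (ClCOC)
Why: double O-alkylation installs base-stable protecting groups that also direct ortho-lithiation.

**Step 9**
Reactants: 10; 11 (isoprene monoepoxide, 2-methyl-2-vinyloxirane)
Product: 12 ((E)-4-[2,5-bis(MOM-oxy)phenyl]-2-methylbut-2-en-1-ol)
Conditions: n-BuLi, THF, 0 °C (directed ortho-metalation); MgBr2·OEt2; CuI (10 mol%), 11, −20 → 0 °C
Reagents that add atoms: none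
Why: the arylmagnesium reagent opens the vinyl epoxide by Cu-catalysed SN2′ attack at the terminal CH2. The bulkier CH2O group ends up trans to the aryl-CH2, which sets the C2=C3 E geometry.

**Step 10**
Reactants: 12
Product: 13 (aryl-prenyl bromide: (E)-1-bromo-4-aryl-2-methylbut-2-ene)
Conditions: PPh3, CBr4, CH2Cl2, 0 °C; used crude
Reagents that add atoms: CBr4 (BrC(Br)(Br)Br)
Why: Appel bromination is neutral, so the MOM acetals survive, and the alkene geometry is retained.

**Step 11**
Reactants: 11
Product: 14 ((E)-2-methyl-4-(phenylsulfonyl)but-2-en-1-ol)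
Conditions: Pd(PPh3)4 (5 mol%), PhSO2Na, THF/H2O, 25–40 °C
Reagents that add atoms: PhSO2Na ([Na+].[O-]S(=O)c1ccccc1)
Why: Tsuji–Trost opening of the vinyl epoxide via a π-allyl-Pd species. Sulfinate attacks the unhindered CH2 terminus. Reversible ionisation of the allylic sulfone funnels the product to the thermodynamic E isomer.

**Step 12**
Reactants: 14
Product: 15 (TBS ether of 14)
Conditions: TBSCl, imidazole, DMF, rt
Reagents that add atoms: TBSCl (CC(C)(C)[Si](C)(C)Cl)
Why: protects the primary alcohol so the sulfone can be deprotonated cleanly.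

**Step 13**
Reactants: 15; 13
Product: 16 (C4–C5 coupled allylic sulfone)
Conditions: n-BuLi (1.05 equiv), THF, −78 °C; DMPU; then 13, −78 → −40 °C
Reagents that add atoms: none
Why: sulfone-stabilised allylic anion alkylation (Biellmann type). The anion reacts at the α-carbon and SN2 at the primary bromide leaves both alkene geometries intact.

**Step 14**
Reactants: 16
Product: 17 (TBSO-aryl-geranyl ether; E,E)
Conditions: Pd(dppp)Cl2 (5–10 mol%), LiBHEt3, THF, 0 °C
Reagents that add atoms: none
Why: Pd-catalysed hydrogenolysis of the allylic sulfone. The π-allyl has one tertiary terminus (C7, bearing Me), so hydride adds at C5 and the C6=C7 alkene stays in place.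

**Step 15**
Reactants: 17
Product: 18 ((2E,6E)-8-aryl-2,6-dimethylocta-2,6-dien-1-ol)
Conditions: TBAF, THF, rt
Reagents that add atoms: none
Why: fluoride cleaves the Si–O bond; the MOM ethers and alkenes are untouched.

**Step 16**
Reactants: 18
Product: 19 (aryl-geranyl bromide, E,E)
Conditions: PPh3, CBr4, CH2Cl2, 0 °C; used crude
Reagents that add atoms: CBr4 (BrC(Br)(Br)Br)
Why: Appel bromination of a primary allylic alcohol with retention of geometry.

**Step 17 (late coupling)**
Reactants: 8; 19
Product: 20 (C8–C9 coupled allylic sulfone)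
Conditions: n-BuLi, THF, −78 °C; DMPU; then 19, −78 → −20 °C
Reagents that add atoms: none
Why: the α-anion of the cyclogeranyl sulfone is alkylated at C9 by the primary allylic bromide (SN2). Attack at the ring carbon would create a hindered quaternary centre, so α-alkylation is favoured. This joins the two ~C10 halves.

**Step 18**
Reactants: 20
Product: 21 (bis-MOM jaspaquinol)
Conditions: Pd(dppp)Cl2 (10 mol%), LiBHEt3, THF, 0 → 25 °C
Reagents that add atoms: none
Why: Pd-catalysed reductive desulfonylation. The π-allyl has one tertiary terminus (ring C2′, bearing Me), so hydride adds at C9 and the tetrasubstituted ring alkene is restored.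

**Step 19**
Reactants: 21
Product: 22 (jaspaquinol)
Conditions: 2 M HCl, THF/MeOH 1:1, 40 °C, Ar, then work up under inert atmosphere
Reagents that add atoms: none
Why: acid hydrolysis of the aryl MOM acetals gives the free hydroquinone; the trisubstituted alkenes survive these dilute, mild conditions.

## Compound list
1 | 2-methylcyclohexanone | CC1CCCCC1=O | starting material
2 | 2,6-dimethylcyclohexanone (cis/trans) | CC1CCCC(C)C1=O | intermediate
3 | 2,2,6-trimethylcyclohexanone | CC1CCCC(C)(C)C1=O | intermediate
4 | 2,6,6-trimethylcyclohex-1-enyl triflate | CC1=C(OS(=O)(=O)C(F)(F)F)C(C)(C)CCC1 | intermediate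
5 | methyl 2,6,6-trimethylcyclohex-1-enecarboxylate | CC1=C(C(=O)OC)C(C)(C)CCC1 | intermediate
6 | β-cyclogeraniol | CC1=C(CO)C(C)(C)CCC1 | intermediate
7 | β-cyclogeranyl bromide | CC1=C(CBr)C(C)(C)CCC1 | intermediate
8 | β-cyclogeranyl phenyl sulfone | CC1=C(CS(=O)(=O)c2ccccc2)C(C)(C)CCC1 | intermediate
9 | hydroquinone | Oc1ccc(O)cc1 | starting material
10 | 1,4-bis(methoxymethoxy)benzene | COCOc1ccc(OCOC)cc1 | intermediate
11 | isoprene monoepoxide | CC1(C=C)CO1 | starting material
12 | (E)-4-[2,5-bis(MOM-oxy)phenyl]-2-methylbut-2-en-1-ol | OC/C(C)=C/Cc1cc(OCOC)ccc1OCOC | intermediate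
13 | (E)-aryl-prenyl bromide | BrC/C(C)=C/Cc1cc(OCOC)ccc1OCOC | intermediate
14 | (E)-2-methyl-4-(phenylsulfonyl)but-2-en-1-ol | OC/C(C)=C/CS(=O)(=O)c1ccccc1 | intermediate
15 | TBS ether of 14 | CC(C)(C)[Si](C)(C)OC/C(C)=C/CS(=O)(=O)c1ccccc1 | intermediate
16 | C4–C5 coupled sulfone | CC(C)(C)[Si](C)(C)OC/C(C)=C/C(S(=O)(=O)c1ccccc1)C/C(C)=C/Cc1cc(OCOC)ccc1OCOC | intermediate
17 | TBS ether of aryl-geranyl alcohol | CC(C)(C)[Si](C)(C)OC/C(C)=C/CC/C(C)=C/Cc1cc(OCOC)ccc1OCOC | intermediate
18 | aryl-geranyl alcohol | OC/C(C)=C/CC/C(C)=C/Cc1cc(OCOC)ccc1OCOC | intermediate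
19 | aryl-geranyl bromide | BrC/C(C)=C/CC/C(C)=C/Cc1cc(OCOC)ccc1OCOC | intermediate
20 | C8–C9 coupled sulfone | CC1=C(C(S(=O)(=O)c2ccccc2)C/C(C)=C/CC/C(C)=C/Cc2cc(OCOC)ccc2OCOC)C(C)(C)CCC1 | intermediate
21 | bis-MOM jaspaquinol | CC1=C(CC/C(C)=C/CC/C(C)=C/Cc2cc(OCOC)ccc2OCOC)C(C)(C)CCC1 | intermediate
22 | jaspaquinol | CC1=C(CC/C(C)=C/CC/C(C)=C/Cc2cc(O)ccc2O)C(C)(C)CCC1 | target

## Totals
Total steps: 19. Longest linear sequence: 10 (both the ring branch, steps 1–7 then 17–19, and the aryl branch, steps 8, 9, 10, 13–19).

**Three steps most likely to fail**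
1. **Step 9** (Cu-catalysed SN2′ arylation of isoprene epoxide): risks are SN2 versus SN2′ regiochemistry and E/Z selectivity.
   - Fallback: build 12 by a Wittig reaction of 2,5-bis(MOM-oxy)phenylacetaldehyde with Ph3P=C(Me)CO2Et, which is E-selective, followed by DIBAL reduction.
2. **Step 11** (Pd-catalysed sulfinate opening of isoprene epoxide): risks are regio- and E/Z selectivity.
   - Fallback: allylic oxidation of prenyl acetate with SeO2/TBHP to the (E)-4-acetoxy-2-methylbut-2-enal, then NaBH4 reduction, Appel bromination, PhSO2Na substitution and acetate methanolysis to give 14.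
3. **Step 18** (desulfonylation next to the crowded tetrasubstituted ring alkene): the π-allyl-Pd may form slowly, or the alkene may isomerise.
   - Fallback: reverse the polarity of the C8–C9 coupling. Convert 19 to its C8 allylic sulfone, alkylate that anion with β-cyclogeranyl bromide 7, and remove the sulfone at the unhindered C8 position.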